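Ring B is numbered C10 (quaternary; methyl, vinyl carbon C1), C5 (isopropenyl carbon C4), C6 (OH), C7 (side chain carbon C11), C8, C9. Because C1 and C4 sit trans on the adjacent ring atoms C10 and C5, a trans-fused lactone C1(=O)–O–C4 can tie a methacrylate (C9=C10) to a dienyl carbinol (C5 to C8).
Retrosynthesis: the two acetates are cut last; vinyl and isopropenyl go back to the lactone carbonyl C1 and the carbinol C4; the C6–O bond goes back to hydroboration of C6=C7; ring B is cut at C5–C10 and C8–C9 (intramolecular Diels–Alder).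
The diene already carries the protected C11 unit on C7; it is joined from vinyl bromide, the dioxanone and (S)-but-3-yn-2-ol (C7–C11 by carbenoid addition, C6–C7 by Sonogashira coupling, E alkene by hydroalumination).
Forward: diene, methacrylate, ring B and lactone ring in one step, C6 hydroxyl, lactone unravelled to vinyl and isopropenyl, deprotection, diacetylation.
Stereochemistry: C4 (S) is bought with the butynol and relayed to C5 and C10 in the cycloaddition; C6 and C7 come from syn hydroboration anti to the axial C10 methyl; C4 is finally erased as the isopropenyl carbon.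
Key step: step 5

Remark: trans ring fusion is assumed to be the major, separable outcome of step 5; in the metalated intermediates 7 and 12 the tertiary hydroxyl is drawn free although it is metal-bound in the flask.

Step 1
Reactants: 1 vinyl bromide; 2 2,2-dimethyl-1,3-dioxan-5-one
Product: 4 5-(1-bromoethenyl)-2,2-dimethyl-1,3-dioxan-5-ol, via 1-bromo-1-lithioethene 3 (not isolated)
Conditions: LiN(iPr)2, THF/Et2O/pentane 4:1:1, −110 °C; then 2, −110 → −78 °C; H2O
Reagents that add atoms: none
Why: α-Deprotonation of vinyl bromide at very low temperature gives the carbenoid 1-bromo-1-lithioethene, whose 1,2-addition to the unhindered ketone should outrun loss of LiBr and enolisation; no stereocentre arises because C11 carries two identical CH2O arms.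

Step 2
Reactants: 4 5-(1-bromoethenyl)-2,2-dimethyl-1,3-dioxan-5-ol; 5 (S)-but-3-yn-2-ol
Product: 6 5-[(5S)-5-hydroxyhex-1-en-3-yn-2-yl]-2,2-dimethyl-1,3-dioxan-5-ol
Conditions: Pd(PPh3)4 (5 mol %), CuI (10 mol %), Et3N, THF, 50 °C
Reagents that add atoms: none
Why: Sonogashira coupling of a 2-bromoalk-1-ene with a terminal alkyne tolerates both free hydroxyls and forms C6–C7 without touching the C4 stereocentre.

Step 3
Reactants: 6 5-[(5S)-5-hydroxyhex-1-en-3-yn-2-yl]-2,2-dimethyl-1,3-dioxan-5-ol
Product: 8 5-[(3E,5S)-5-hydroxyhexa-1,3-dien-2-yl]-2,2-dimethyl-1,3-dioxan-5-ol, via cyclic alkenylaluminate 7 (not isolated)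
Conditions: NaAlH2(OCH2CH2OMe)2, THF, 0 °C → rt; H2O
Reagents that add atoms: none
Why: Alkoxide-directed trans-hydroalumination of the propargylic alcohol (hydride to C5, aluminium to C6 in a five-membered aluminate) and protonolysis with retention should give only the E alkene C5=C6, the 1,1-disubstituted alkene and the acetonide being inert.

Step 4
Reactants: 8 5-[(3E,5S)-5-hydroxyhexa-1,3-dien-2-yl]-2,2-dimethyl-1,3-dioxan-5-ol; 9 methacryloyl chloride
Product: 10 (2S,3E)-5-(5-hydroxy-2,2-dimethyl-1,3-dioxan-5-yl)hexa-3,5-dien-2-yl 2-methylprop-2-enoate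
Conditions: Et3N, DMAP (cat.), CH2Cl2, −20 → 0 °C
Reagents that add atoms: none
Why: DMAP-catalysed O-acylation should take the secondary allylic hydroxyl at C4 only, the tertiary hydroxyl at C11 being far too hindered under these conditions.

Step 5
Reactants: 10 (2S,3E)-5-(5-hydroxy-2,2-dimethyl-1,3-dioxan-5-yl)hexa-3,5-dien-2-yl 2-methylprop-2-enoate
Product: 11 (3S,3aR,7aR)-5-(5-hydroxy-2,2-dimethyl-1,3-dioxan-5-yl)-3,7a-dimethyl-3a,6,7,7a-tetrahydro-2-benzofuran-1(3H)-one
Conditions: toluene (0.01 M), BHT (cat.), sealed tube, 170 °C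
Reagents that add atoms: none
Why: This is a thermal, concerted, suprafacial [4+2] cycloaddition of the methacrylate C9=C10 onto the diene C5=C6–C7=C8, the closest known reaction type being the intramolecular Diels–Alder reaction of ester-linked 1,3,8-nonatrienes (pentadienyl acrylates). Ring B closes as a cyclohexene through the new bonds C5–C10 and C8–C9, and the five-membered lactone closes as the fused (not bridged) ring because the three-atom tether C4–O–C1 joins the diene terminus C5 to the inner dienophile carbon C10. The new centres C5 and C10 are set together: the C4 stereocentre fixes the diene face, since allylic strain keeps H-4 eclipsed with C5=C6 and turns the C4 methyl away from the incoming dienophile, and the exo placement of the tether carbonyl (methyl endo) gives the trans fusion with C1 trans to C4. The step needs trans over cis fusion and one diene face; the E geometry of C5=C6, the planar ester held in the short tether and the C4 methyl should secure both, and the minor cis-fused adduct expected from the endo-carbonyl mode would be removed by chromatography. The bulky C7 substituent is remote from the tether, favours the s-cis diene and lands on the ring alkene C6=C7, where oxygen must still be added.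

Step 6
Reactants: 11 (3S,3aR,7aR)-5-(5-hydroxy-2,2-dimethyl-1,3-dioxan-5-yl)-3,7a-dimethyl-3a,6,7,7a-tetrahydro-2-benzofuran-1(3H)-one
Product: 13 (3S,3aS,4R,5R,7aR)-4-hydroxy-5-(5-hydroxy-2,2-dimethyl-1,3-dioxan-5-yl)-3,7a-dimethylhexahydro-2-benzofuran-1(3H)-one, via C6 alkylborane 12 (not isolated)
Conditions: BH3·THF, THF, 0 °C → rt; then H2O2 (30% aq.), NaOAc (aq.), 0 °C → rt
Reagents that add atoms: borane–tetrahydrofuran, [BH3-][O+]1CCCC1 (boron of 12); hydrogen peroxide, OO (oxygen on C6)
Why: Hydroboration–oxidation puts boron on the less substituted C6 and, by syn addition from the α face opposite the axial C10 methyl of the locked trans-fused bicycle, sets C6 (α-OH) and C7 (α-H, side chain β) in one operation with retention on oxidation, while the neopentyl lactone carbonyl should react with borane much more slowly than the alkene.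

Step 7
Reactants: 13 (3S,3aS,4R,5R,7aR)-4-hydroxy-5-(5-hydroxy-2,2-dimethyl-1,3-dioxan-5-yl)-3,7a-dimethylhexahydro-2-benzofuran-1(3H)-one
Product: 14 bis(triethylsilyl) ether of 13
Conditions: Et3SiOTf (3 equiv), 2,6-lutidine, CH2Cl2, −78 → 0 °C
Reagents that add atoms: triethylsilyl trifluoromethanesulfonate, CC[Si](CC)(CC)OS(=O)(=O)C(F)(F)F
Why: Silylation with a silyl triflate is strong enough for the hindered secondary C6 hydroxyl and the tertiary C11 hydroxyl alike, giving one defined, fully protected lactone.

Step 8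
Reactants: 14 bis(triethylsilyl) ether of 13
Product: 15 lactol of 14 (C1 hemiacetal)
Conditions: iBu2AlH (1.3 equiv), CH2Cl2, −78 °C; aq. work-up
Reagents that add atoms: none
Why: Partial reduction of a γ-lactone by iBu2AlH should stop at the lactol because the tetrahedral aluminium alkoxide is stable at −78 °C; the anomeric mixture at C1 is of no consequence.

Step 9
Reactants: 15 lactol of 14 (C1 hemiacetal)
Product: 17 C10-vinyl C4-carbinol (5-[(1S)-1-hydroxyethyl] compound), via hydroxy aldehyde 16 (not isolated)
Conditions: Ph3PCH3Br, KOtBu (4 equiv each), THF, 0 °C → reflux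
Reagents that add atoms: methyltriphenylphosphonium bromide, C[P+](c1ccccc1)(c1ccccc1)c1ccccc1.[Br-]
Why: Wittig methylenation traps the ring-opened hydroxy aldehyde; the aldehyde on quaternary C10 has no α-hydrogen to epimerise, and the reaction turns C1 into the vinyl carbon and frees the C4 hydroxyl.

Step 10
Reactants: 17 C10-vinyl C4-carbinol (5-[(1S)-1-hydroxyethyl] compound)
Product: 18 C4 methyl ketone (5-acetyl compound)
Conditions: Dess–Martin periodinane, pyridine, CH2Cl2, 0 °C → rt
Reagents that add atoms: none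
Why: Dess–Martin oxidation of the secondary alcohol erases the auxiliary centre C4; C5 is now α to a ketone but already holds the acetyl group equatorial and trans to both neighbours, so equilibration could only confirm it.

Step 11
Reactants: 18 C4 methyl ketone (5-acetyl compound)
Product: 19 5-isopropenyl bis(triethylsilyl) ether acetonide
Conditions: Cp2TiMe2 (3 equiv), toluene, 70 °C, dark
Reagents that add atoms: dimethyltitanocene Cp2TiMe2, C[Ti](C)(C1C=CC=C1)C1C=CC=C1
Why: Petasis methylenation through Cp2Ti=CH2 is non-basic, so the hindered methyl ketone should be olefinated without enolisation, C5 epimerisation or β-elimination of the C6 silyloxy group.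

Step 12
Reactants: 19 5-isopropenyl bis(triethylsilyl) ether acetonide
Product: 20 2-[(1R,2R,3S,4S)-4-ethenyl-2-hydroxy-4-methyl-3-(prop-1-en-2-yl)cyclohexyl]propane-1,2,3-triol
Conditions: HCl (1 M aq.), THF, rt
Reagents that add atoms: none
Why: Acid-catalysed hydrolysis cleaves the acetonide and both triethylsilyl ethers in one operation, under conditions mild enough for the isopropenyl and vinyl groups.

Step 13
Reactants: 20 2-[(1R,2R,3S,4S)-4-ethenyl-2-hydroxy-4-methyl-3-(prop-1-en-2-yl)cyclohexyl]propane-1,2,3-triol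
Product: 21 2-[(1R,2R,3S,4S)-4-ethenyl-2-hydroxy-4-methyl-3-(prop-1-en-2-yl)cyclohexyl]-2-hydroxypropane-1,3-diyl diacetate (CNP0273389.1)
Conditions: Ac2O (2.2 equiv), pyridine, CH2Cl2, 0 °C
Reagents that add atoms: acetic anhydride, CC(=O)OC(C)=O
Why: Selective O-acylation: the two primary hydroxyls should react much faster than the secondary C6 hydroxyl flanked by two ring substituents, and the tertiary hydroxyl is not acetylated under these conditions.

Compound list
1 | vinyl bromide | C=CBr | starting material
2 | 2,2-dimethyl-1,3-dioxan-5-one | CC1(C)OCC(=O)CO1 | starting material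
3 | 1-bromo-1-lithioethene (in situ) | [Li]C(Br)=C | intermediate
4 | 5-(1-bromoethenyl)-2,2-dimethyl-1,3-dioxan-5-ol | C=C(Br)C1(O)COC(C)(C)OC1 | intermediate
5 | (S)-but-3-yn-2-ol | C#C[C@H](C)O | starting material
6 | 5-[(5S)-5-hydroxyhex-1-en-3-yn-2-yl]-2,2-dimethyl-1,3-dioxan-5-ol | C=C(C#C[C@H](C)O)C1(O)COC(C)(C)OC1 | intermediate
7 | cyclic alkenylaluminate (in situ; Al on C6 and on the C4 oxygen, sodium salt) | C=C(C1(O)COC(C)(C)OC1)C2=C[C@H](C)O[Al-]2(OCCOC)OCCOC.[Na+] | intermediate
8 | 5-[(3E,5S)-5-hydroxyhexa-1,3-dien-2-yl]-2,2-dimethyl-1,3-dioxan-5-ol | C=C(/C=C/[C@H](C)O)C1(O)COC(C)(C)OC1 | intermediate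
9 | methacryloyl chloride | C=C(C)C(=O)Cl | starting material
10 | (2S,3E)-5-(5-hydroxy-2,2-dimethyl-1,3-dioxan-5-yl)hexa-3,5-dien-2-yl 2-methylprop-2-enoate | C=C(/C=C/[C@H](C)OC(=O)C(C)=C)C1(O)COC(C)(C)OC1 | intermediate
11 | (3S,3aR,7aR)-5-(5-hydroxy-2,2-dimethyl-1,3-dioxan-5-yl)-3,7a-dimethyl-3a,6,7,7a-tetrahydro-2-benzofuran-1(3H)-one (trans-fused) | O=C3[C@]1(C)CCC(C2(O)COC(C)(C)OC2)=C[C@H]1[C@H](C)O3 | intermediate
12 | C6 alkylborane of 11 (in situ; boron α on C6, hydrogen α on C7; drawn as RBH2) | O=C3[C@]1(C)CC[C@@H](C2(O)COC(C)(C)OC2)[C@H](B)[C@H]1[C@H](C)O3 | intermediate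
13 | (3S,3aS,4R,5R,7aR)-4-hydroxy-5-(5-hydroxy-2,2-dimethyl-1,3-dioxan-5-yl)-3,7a-dimethylhexahydro-2-benzofuran-1(3H)-one | O=C3[C@]1(C)CC[C@@H](C2(O)COC(C)(C)OC2)[C@H](O)[C@H]1[C@H](C)O3 | intermediate
14 | bis(triethylsilyl) ether of 13 (silyl on the C6 oxygen and on the C11 oxygen) | O=C3[C@]1(C)CC[C@@H](C2(O[Si](CC)(CC)CC)COC(C)(C)OC2)[C@H](O[Si](CC)(CC)CC)[C@H]1[C@H](C)O3 | intermediate
15 | lactol of 14 (C1 hemiacetal, anomer mixture) | OC3[C@]1(C)CC[C@@H](C2(O[Si](CC)(CC)CC)COC(C)(C)OC2)[C@H](O[Si](CC)(CC)CC)[C@H]1[C@H](C)O3 | intermediate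
16 | ring-opened hydroxy aldehyde of 15 (in situ; formyl on C10, (1S)-1-hydroxyethyl on C5) | O=C[C@]1(C)CC[C@@H](C2(O[Si](CC)(CC)CC)COC(C)(C)OC2)[C@H](O[Si](CC)(CC)CC)[C@H]1[C@H](C)O | intermediate
17 | C10-vinyl C4-carbinol: ring of 21 with both silyl ethers and the acetonide, (1S)-1-hydroxyethyl on C5 | C=C[C@]1(C)CC[C@@H](C2(O[Si](CC)(CC)CC)COC(C)(C)OC2)[C@H](O[Si](CC)(CC)CC)[C@H]1[C@H](C)O | intermediate
18 | C4 methyl ketone: as 17 with acetyl on C5 | C=C[C@]1(C)CC[C@@H](C2(O[Si](CC)(CC)CC)COC(C)(C)OC2)[C@H](O[Si](CC)(CC)CC)[C@H]1C(C)=O | intermediate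
19 | 5-isopropenyl compound: bis(triethylsilyl) ether acetonide of 20 | C=C[C@]1(C)CC[C@@H](C2(O[Si](CC)(CC)CC)COC(C)(C)OC2)[C@H](O[Si](CC)(CC)CC)[C@H]1C(C)=C | intermediate
20 | 2-[(1R,2R,3S,4S)-4-ethenyl-2-hydroxy-4-methyl-3-(prop-1-en-2-yl)cyclohexyl]propane-1,2,3-triol | C=C[C@]1(C)CC[C@@H](C(O)(CO)CO)[C@H](O)[C@H]1C(C)=C | intermediate
21 | 2-[(1R,2R,3S,4S)-4-ethenyl-2-hydroxy-4-methyl-3-(prop-1-en-2-yl)cyclohexyl]-2-hydroxypropane-1,3-diyl diacetate (CNP0273389.1; 5S,6R,7R,10S) | C=C[C@]1(C)CC[C@@H](C(O)(COC(C)=O)COC(C)=O)[C@H](O)[C@H]1C(=C)C | target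

Total step count: 13. Longest linear sequence: 13 steps (from 1 and 2 to 21; 5 and 9 enter as bought).

Steps most likely to fail

Step 5. The exo-carbonyl (trans-fusing) mode may not win clearly over the endo-carbonyl (cis-fusing) mode, and polymerisation or loss of methacrylic acid may compete at the temperature the ester needs to reach its reactive conformation. The fallback changes the dienophile to a mesaconate, whose E ester on C9 prefers the endo position and thereby forces the tether carbonyl exo. It sets out from 8. Mesaconic acid and allyl alcohol (acid catalysis, esterification at the less hindered carboxyl) would give 4-allyl hydrogen mesaconate F1. Esterification of 8 with it (DCC, DMAP) would give the mixed mesaconate F2, and its intramolecular Diels–Alder reaction (toluene, about 110 °C) the trans-fused lactone allyl ester F3. Deallylation with Pd(PPh3)4 and morpholine would give the C9 carboxylic acid F4. Barton decarboxylation through the N-acyloxypyridine-2-thione F5 (DCC, N-hydroxypyridine-2-thione; then hν, t-BuSH) would remove the carboxyl and come back to the route at 11.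

Step 6. Borane may reduce the lactone carbonyl while the hindered trisubstituted alkene reacts slowly, or addition may leak to the β face. The fallback sets out from 11 and adds the oxygen first. mCPBA epoxidation anti to the axial C10 methyl would give the α-epoxide F6. Cp2TiCl (trivalent titanium, from Cp2TiCl2 and Zn) with 1,4-cyclohexadiene in THF would open it homolytically at the tertiary C7, and axial hydrogen-atom transfer to that radical would leave the side chain equatorial. This comes back to the route at 13 without any hydride reagent near the lactone.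

Step 1. The carbenoid may lose LiBr, or proton transfer from the enolisable ketone may outrun addition. The fallback sets out from 2 and builds the diene by metathesis. HC≡CMgBr in THF would give 5-ethynyl-2,2-dimethyl-1,3-dioxan-5-ol F7. Ethylene–alkyne metathesis (second-generation Grubbs catalyst RuCl2(=CHPh)(PCy3)(H2IMes), ethylene, toluene) would give 5-(buta-1,3-dien-2-yl)-2,2-dimethyl-1,3-dioxan-5-ol F8. Cross-metathesis of its vinyl terminus with (S)-but-3-en-2-ol (same catalyst) should give the thermodynamically favoured E dienol and come back to the route at 8, bypassing 4 and 6.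

Further compounds
F1 | step 5 | (2E)-2-methyl-4-oxo-4-(prop-2-en-1-yloxy)but-2-enoic acid (4-allyl hydrogen mesaconate) | OC(=O)/C(C)=C/C(=O)OCC=C
F2 | step 5 | 4-allyl 1-[(2S,3E)-5-(5-hydroxy-2,2-dimethyl-1,3-dioxan-5-yl)hexa-3,5-dien-2-yl] (2E)-2-methylbut-2-enedioate | C=C(/C=C/[C@H](C)OC(=O)/C(C)=C/C(=O)OCC=C)C1(O)COC(C)(C)OC1
F3 | step 5 | allyl ester of the trans-fused lactone 11 carrying a β-carboxyl on C9 (cis to the C10 methyl) | O=C3[C@]1(C)[C@@H](C(=O)OCC=C)CC(C2(O)COC(C)(C)OC2)=C[C@H]1[C@H](C)O3
F4 | step 5 | C9 carboxylic acid of lactone 11 | O=C3[C@]1(C)[C@@H](C(=O)O)CC(C2(O)COC(C)(C)OC2)=C[C@H]1[C@H](C)O3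
F5 | step 5 | N-acyloxypyridine-2-thione (Barton ester) of F4 | O=C3[C@]1(C)[C@@H](C(=O)ON4C=CC=CC4=S)CC(C2(O)COC(C)(C)OC2)=C[C@H]1[C@H](C)O3
F6 | step 6 | 6α,7α-epoxide of lactone 11 | O=C3[C@]1(C)CC[C@]2(C4(O)COC(C)(C)OC4)O[C@@H]2[C@H]1[C@H](C)O3
F7 | step 1 | 5-ethynyl-2,2-dimethyl-1,3-dioxan-5-ol | C#CC1(O)COC(C)(C)OC1
F8 | step 1 | 5-(buta-1,3-dien-2-yl)-2,2-dimethyl-1,3-dioxan-5-ol | C=CC(=C)C1(O)COC(C)(C)OC1
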